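## Structural features

The target is a sesquineolignan with three aromatic rings: a guaiacyl ring A, a syringyl ring B, and a guaiacyl-type ring C that carries a 3-hydroxypropyl chain. Rings B and C are joined through a 2-aryl-3-hydroxymethyl-2,3-dihydrobenzofuran: O1, C3a and C7a belong to ring C, and C2 carries ring B. C2 and C3 are adjacent stereocentres, both R, with ring B and the CH2OH group cis, which is the less stable arrangement. Ring A is attached through an arylglycerol β-aryl ether to the 4-oxygen of ring B; its adjacent stereocentres, the benzylic carbinol Cα (R) and the ether carbon Cβ (S), are erythro. The two stereo pairs are too far apart to steer each other, so each must be set by a reagent or an auxiliary. The fragile points are the cis benzylic aryl ether C2–O1 (acid epimerises it to trans, and a free phenoxide on ring B para to C2 could open it through a quinone methide) and the benzylic alcohol Cα on an electron-rich ring. The real difficulty is to obtain the cis relation at C2/C3 and the erythro relation at Cα/Cβ, each in the right absolute sense. The key step uses the 1,3-relation across C3 between the oxygen of the C3 CH2OH group and the O1–C2 bond: if that CH2–O oxygen is bonded to C2 instead, C2, C3, CH2 and O form an oxetane, and the ring C phenol oxygen (the future O1) sits five atoms from C2.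

## Logic of the disconnections

**30 to 28.** The three O–Si bonds are cut first (29), then the C–H bond of the Cα carbinol, which leads to aryl ketone 28. The reason is that a boron aldol of an aryloxyacetyl imide gives the syn adduct, which in arylglycerol terms is threo, whereas the target is erythro. The anti glycolate aldols that would give erythro directly need strong Lewis acids that the cis ring may not tolerate. The gain is that Cα is uncoupled from Cβ and set by a chiral reduction catalyst. The demand is that the reduction must not enolise Cβ.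

**28 to 23 + 24.** The benzylic oxidation level is taken back to diol 27, the auxiliary is put back (26), and the Cα–Cβ bond is cut by an aldol. The reason is that the auxiliary fixes Cβ absolutely, and the Cα configuration formed alongside is later replaced. The gain is that ring A arrives as the simple aldehyde 24. The demand is clean enolisation of 23 in the presence of the cis ring, and an oxidation 27 to 28 that touches only the benzylic hydroxyl.

**23 to 19.** The N–acyl bond is cut (21), and the carboxyl carbon is recognised as the oxidised inner carbon of an O-allyl group (19). The reason is that the ring B oxygen then never appears as a free phenoxide, which could open the cis ring through a quinone methide, and no deprotection step is spent. The gain is that one group serves as protecting group from 11 to 19 and as latent carboxymethyl unit. The demand is an alkene cleavage that spares electron-rich arenes.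

**19 to 17 (key disconnection).** After removal of the silyl group (18), the O1–C2 bond is cut and C2 is joined to the oxygen of the C3 CH2OH group, giving oxetane 17. The reason is that a cis-oxetane is the product of a syn aldol, and inversion at C2 turns it into the cis-dihydrobenzofuran. The gain is that the ring and the C2 stereocentre are traced to acyclic stereocontrol, with the leaving oxygen kept as the CH2OH group. The demand is twofold: the phenoxide must attack C2 and not the oxetane CH2 carbon (both closures are 5-exo-tet), and it must do so with inversion. For this reason ring B in 17 carries a plain ether and not a sulfonate. A strongly withdrawing group would remove the benzylic activation of C2 and hand the attack to the unhindered CH2 carbon. A carbonate base combined with a lithium salt would only precipitate Li2CO3, so a lithium amide is used.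

**17 to 14.** The aryl O–Si bond is restored (16) and the oxetane O–CH2 bond is cut to diol 14 via its primary sulfonate 15. The reason is that this closure changes no bond at a stereocentre. The gain is an acyclic syn 1,3-diol. The demand is that ring closure must outrun fragmentation of the alkoxide, and the ring C phenol must stay masked, since a free phenoxide would displace the sulfonate itself.

**14 to 9 + 11.** The auxiliary is put back (13) and the bond between the two future ring carbons C2 and C3 is cut by a syn aldol. The reason is that both stereocentres are set together and reliably. The gain is two simple aromatic pieces. The demand is the (S)-auxiliary, which gives the (2S,3S) adduct.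

**9 to 1 + 2, and 11 to 10 + 2.** The N–acyl bond (7), the alkene cleavage (5), the O–Si bonds (4), the aryl–allyl C–C bond (3) and the allyl ether are cut in turn; 11 comes from 10 and 2. The reason is that an acetic acid unit ortho to a phenol is the oxidised product of a Claisen rearrangement. The gain is commercial 1, 2 and 10. The demand is that the allyl group migrates to the only free ortho position.

## Other disconnections considered

**Alternative 1:** The cut is the aryl C7a–O1 bond. Forward, the benzylic alkoxide of the fluoro aldehyde A2 (KN(SiMe3)2) displaces fluoride para to the formyl group and gives A1.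
- In favour: the closure touches neither stereocentre and has only one possible site. On the security of the ring-closing mechanism it is better than the chosen plan, which must control both site and inversion.
- Against: C2 is retained, so A2 needs the anti aldol relation, which is harder to reach for an arylacetyl imide than the syn relation used here, or costs an inversion. Ring C must be built as a fluoro formyl arene. The formyl group must then be extended by two carbons and reduced, with a benzyl ether and a benzylic C–O bond present during any hydrogenation. An alkoxide beside an aldehyde may also add to it.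
- Comparison: equal in relying on auxiliary aldol chemistry for the stereocentres; probably two to three steps longer to the common core.

**Alternative 2:** The cut is C2–C3. Forward, the achiral diazo ester A4 undergoes carbenoid insertion into the benzylic C–H bond under the divalent rhodium carboxylate Rh2(S-PTTL)4 (or its mirror image) and gives the cis ester A3.
- In favour: one catalytic step makes the ring and both stereocentres from a precursor a few steps from phenols, and both ester groups of A3 can be reduced together to the two primary alcohols. On step economy and on use of chirality it is better than the chosen plan.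
- Against: the C–H bond is benzylic, next to oxygen and on a very electron-rich ring, so a stepwise hydride-transfer course may compete with concerted insertion and erode cis selectivity and enantiopurity. A neighbouring methoxy group may intercept the carbenoid as an ylide. The enantiopurity rests on the catalyst alone, with no separable diastereomers. The C3–H of A3 is acidic and may epimerise to trans during reduction.
- Comparison: equal in that cis is a kinetic outcome in both plans; the chosen plan is longer but its stereocentres come from separable auxiliary adducts.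

**Alternative 3:** The cut is C3–C3a. Forward, photolysis of the diazo ketone A6 in methanol causes Wolff ring contraction and ketene trapping to give A5.
- In favour: C2 could come from a catalytic asymmetric flavanone synthesis, and A5 is of the same type as A3, so what follows is equal to Alternative 2.
- Against: diazo transfer needs base, under which the pyranone ring can open and reclose by a retro-oxa-Michael path and racemise C2. The carbene has a neighbouring C2–H whose 1,2-shift would compete with aryl migration and destroy the stereocentre. C3 is set only by the face of protonation after ketene trapping, a kinetic preference of uncertain size for the less stable cis ester.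
- Comparison: step count similar to the chosen plan; stereocontrol at both centres weaker.

Key step: step 11

Remark: the cis-(2S,3R)-oxetane and the cis-(2R,3R)-dihydrobenzofuran are consistent with inversion at C2 alone, so the structures needed no correction; the changes are in protecting groups (allyl ether on ring B, triisopropylsilyl = TIPS on ring C and the chain) and in the reagents.
Remark: both enantiomers of 4-benzyloxazolidin-2-one are taken as purchased reagents and 24 (TBS = tert-butyldimethylsilyl) as a purchased starting material.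
Remark: "CoreAr–O" below means 4-[(2R,3R)-7-methoxy-3-(triisopropylsilyloxymethyl)-5-(3-triisopropylsilyloxypropyl)-2,3-dihydrobenzofuran-2-yl]-2,6-dimethoxyphenoxy.

## Steps

Step 1
Reactants: 1 dihydroconiferyl alcohol [4-(3-hydroxypropyl)-2-methoxyphenol]; 2 allyl bromide
Product: 3 3-[3-methoxy-4-(prop-2-enyloxy)phenyl]propan-1-ol
Conditions: K2CO3, acetone, reflux
Reagents that add atoms: none
Why: Williamson ether synthesis; the carbonate deprotonates only the phenol, so the primary alcohol stays free.

Step 2
Reactants: 3 3-[3-methoxy-4-(prop-2-enyloxy)phenyl]propan-1-ol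
Product: 4 4-(3-hydroxypropyl)-2-methoxy-6-(prop-2-enyl)phenol
Conditions: PhNEt2, 200 °C
Reagents that add atoms: none
Why: Aromatic Claisen rearrangement; one ortho position carries the methoxy group and the para position the side chain, so the allyl group can only end at the free ortho carbon.

Step 3
Reactants: 4 4-(3-hydroxypropyl)-2-methoxy-6-(prop-2-enyl)phenol
Product: 5 triisopropyl{2-methoxy-6-(prop-2-enyl)-4-[3-(triisopropylsilyloxy)propyl]phenoxy}silane
Conditions: TIPSOTf (2.4 equiv), 2,6-lutidine, CH2Cl2, 0 °C to rt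
Reagents that add atoms: triisopropylsilyl triflate, CC(C)[Si](OS(=O)(=O)C(F)(F)F)(C(C)C)C(C)C
Why: Silylation of both hydroxyls in one operation; the hindered aryl silyl ether should resist transfer to alkoxides in later basic steps, yet fluoride cleaves it much faster than the alkyl silyl ether.

Step 4
Reactants: 5 triisopropyl{2-methoxy-6-(prop-2-enyl)-4-[3-(triisopropylsilyloxy)propyl]phenoxy}silane
Product: 7 2-{3-methoxy-2-(triisopropylsilyloxy)-5-[3-(triisopropylsilyloxy)propyl]phenyl}acetic acid, via arylacetaldehyde 6 (not isolated)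
Conditions: OsO4 (cat.), NaIO4, 2,6-lutidine, dioxane–H2O, rt; crude 6, NaClO2, NaH2PO4, 2-methyl-2-butene, t-BuOH–H2O, 0 °C to rt
Reagents that add atoms: sodium periodate with catalytic OsO4 (aldehyde oxygen), [Na+].[O-]I(=O)(=O)=O; sodium chlorite (second acid oxygen), [Na+].[O-]Cl=O
Why: Lemieux–Johnson cleavage of the terminal alkene, then Pinnick oxidation of the crude aldehyde; both are near neutral and spare the silyl ethers and the electron-rich ring.

Step 5
Reactants: 7 2-{3-methoxy-2-(triisopropylsilyloxy)-5-[3-(triisopropylsilyloxy)propyl]phenyl}acetic acid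
Product: 9 (S)-4-benzyl-3-(2-{3-methoxy-2-(triisopropylsilyloxy)-5-[3-(triisopropylsilyloxy)propyl]phenyl}acetyl)oxazolidin-2-one, via mixed pivalic anhydride 8 (not isolated)
Conditions: t-BuCOCl, Et3N, THF, −20 °C; then LiCl, (S)-4-benzyloxazolidin-2-one, −20 °C to rt
Reagents that add atoms: pivaloyl chloride (in 8 only), CC(C)(C)C(=O)Cl; (S)-4-benzyloxazolidin-2-one, O=C1N[C@@H](Cc2ccccc2)CO1
Why: N-acylation of the oxazolidinone through the mixed anhydride with LiCl/Et3N activation, a standard one-flask imide synthesis.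

Step 6
Reactants: 10 syringaldehyde [4-hydroxy-3,5-dimethoxybenzaldehyde]; 2 allyl bromide
Product: 11 3,5-dimethoxy-4-(prop-2-enyloxy)benzaldehyde
Conditions: K2CO3, DMF, 60 °C
Reagents that add atoms: none
Why: Williamson ether synthesis; the allyl ether keeps ring B as a non-deactivated, non-phenolic aryl group for the key step and is the latent carboxymethyl group of step 13.

Step 7
Reactants: 9 (S)-4-benzyl-3-(2-{3-methoxy-2-(triisopropylsilyloxy)-5-[3-(triisopropylsilyloxy)propyl]phenyl}acetyl)oxazolidin-2-one; 11 3,5-dimethoxy-4-(prop-2-enyloxy)benzaldehyde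
Product: 13 (S)-4-benzyl-3-[(2S,3S)-3-[3,5-dimethoxy-4-(prop-2-enyloxy)phenyl]-3-hydroxy-2-{3-methoxy-2-(triisopropylsilyloxy)-5-[3-(triisopropylsilyloxy)propyl]phenyl}propanoyl]oxazolidin-2-one, via dibutylboron (Z)-enolate 12 (not isolated)
Conditions: Bu2BOTf, i-Pr2NEt, CH2Cl2, −78 to 0 °C; 11, −78 to 0 °C; pH 7 buffer, MeOH, H2O2, 0 °C
Reagents that add atoms: dibutylboron triflate (in 12 only), CCCCB(CCCC)OS(=O)(=O)C(F)(F)F
Why: Evans syn aldol reaction; the (Z)-boron enolate reacts through a chair Zimmerman–Traxler transition state on the face away from the benzyl group of the (S)-auxiliary, which sets C2 (S) and C3 (S) together in the syn relation.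

Step 8
Reactants: 13 the (2S,3S) aldol adduct
Product: 14 (1S,2R)-1-[3,5-dimethoxy-4-(prop-2-enyloxy)phenyl]-2-{3-methoxy-2-(triisopropylsilyloxy)-5-[3-(triisopropylsilyloxy)propyl]phenyl}propane-1,3-diol
Conditions: LiBH4, THF–MeOH, 0 °C
Reagents that add atoms: none
Why: Reductive removal of the auxiliary from the N-acyl oxazolidinone; both stereocentres are untouched (the descriptor at C2 changes only through priorities) and the auxiliary is recovered.

Step 9
Reactants: 14 the (1S,2R) syn diol
Product: 16 cis-(2S,3R)-2-[3,5-dimethoxy-4-(prop-2-enyloxy)phenyl]-3-{3-methoxy-2-(triisopropylsilyloxy)-5-[3-(triisopropylsilyloxy)propyl]phenyl}oxetane, via primary monotosylate 15 (not isolated)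
Conditions: TsCl, Et3N, DMAP (cat.), CH2Cl2, 0 °C; crude 15, NaH, THF, 0 °C to rt
Reagents that add atoms: 4-toluenesulfonyl chloride (in 15 only), Cc1ccc(cc1)S(Cl)(=O)=O
Why: Selective sulfonylation of the primary hydroxyl, then intramolecular Williamson etherification (4-exo-tet) by the benzylic alkoxide at the CH2 carbon; no bond at a stereocentre changes, so the syn diol should give the cis-oxetane.

Step 10
Reactants: 16 the bis-silylated cis-oxetane
Product: 17 2-{(2S,3R)-2-[3,5-dimethoxy-4-(prop-2-enyloxy)phenyl]oxetan-3-yl}-6-methoxy-4-[3-(triisopropylsilyloxy)propyl]phenol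
Conditions: Bu4NF (1.05 equiv), AcOH (1.05 equiv), THF, 0 °C; pH 7 work-up, base-washed silica
Reagents that add atoms: none
Why: Fluoride cleaves the aryl silyl ether much faster than the primary alkyl silyl ether, and the acetic acid buffer keeps the phenol protonated so that the oxetane is not opened in an uncontrolled way.

Step 11
Reactants: 17 2-{(2S,3R)-2-[3,5-dimethoxy-4-(prop-2-enyloxy)phenyl]oxetan-3-yl}-6-methoxy-4-[3-(triisopropylsilyloxy)propyl]phenol
Product: 18 {(2R,3R)-2-[3,5-dimethoxy-4-(prop-2-enyloxy)phenyl]-7-methoxy-5-[3-(triisopropylsilyloxy)propyl]-2,3-dihydrobenzofuran-3-yl}methanol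
Conditions: LiN(SiMe3)2 (1.05 equiv), toluene–THF, −78 to 0 °C; LiN(SO2CF3)2 (1 equiv), 60 °C; aq. NH4Cl
Reagents that add atoms: none
Why: The amide base turns the phenol into its lithium phenoxide, and lithium ions coordinate the oxetane oxygen and lengthen the benzylic C2–O bond. The phenoxide oxygen then attacks C2 from the side opposite the leaving oxygen in an SN2 process, which forms the O1–C2 bond and releases the oxetane oxygen as the alkoxide of the C3 CH2OH group. The closest known reaction type is the lithium-salt-promoted intramolecular opening of 3-(2-hydroxyaryl)oxetanes to 2,3-dihydrobenzofuran-3-ylmethanols, together with the stereospecific benzylic opening of 2-aryl oxiranes and oxetanes by phenols. The dihydrofuran ring closes in the 5-exo-tet mode, driven by release of four-ring strain and of the eclipsing between the two cis aryl groups as C2 flattens. The new stereocentre C2 is controlled by the substrate: inversion of the (S)-oxetane carbon gives 2R while C3 (R) is untouched, so ring B and CH2OH end up cis. Two selectivities are needed, attack at C2 and not at the unsubstituted oxetane carbon (also 5-exo-tet), and inversion and not ionisation. The first rests on benzylic activation of C2 under lithium coordination, which is why ring B carries an ether and no electron-withdrawing sulfonate. The second rests on the absence of any Brønsted acid, on the tethered anionic nucleophile, and on ring B, whose 4-alkoxy group is twisted out of conjugation between two methoxy groups and which has no free para-hydroxyl that could form a quinone methide.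

Step 12
Reactants: 18 the cis-dihydrobenzofuranylmethanol
Product: 19 (2R,3R)-2-[3,5-dimethoxy-4-(prop-2-enyloxy)phenyl]-7-methoxy-3-(triisopropylsilyloxymethyl)-5-[3-(triisopropylsilyloxy)propyl]-2,3-dihydrobenzofuran
Conditions: TIPSCl, imidazole, DMF, rt
Reagents that add atoms: triisopropylsilyl chloride, CC(C)[Si](Cl)(C(C)C)C(C)C
Why: Standard silylation of the primary alcohol, needed because the coming acylation and boron enolate steps do not tolerate a free hydroxyl.

Step 13
Reactants: 19 the bis-silylated allyl ether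
Product: 21 2-(CoreAr–O)acetic acid, via aryloxyacetaldehyde 20 (not isolated)
Conditions: OsO4 (cat.), NaIO4, 2,6-lutidine, dioxane–H2O, rt; crude 20, NaClO2, NaH2PO4, 2-methyl-2-butene, t-BuOH–H2O, 0 °C to rt
Reagents that add atoms: sodium periodate with catalytic OsO4 (aldehyde oxygen), [Na+].[O-]I(=O)(=O)=O; sodium chlorite (second acid oxygen), [Na+].[O-]Cl=O
Why: Lemieux–Johnson cleavage of the aryl allyl ether and Pinnick oxidation give the aryloxyacetic acid directly, so the ring B oxygen is never set free as a phenoxide that could open the cis ring.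

Step 14
Reactants: 21 2-(CoreAr–O)acetic acid
Product: 23 (R)-4-benzyl-3-[2-(CoreAr–O)acetyl]oxazolidin-2-one, via mixed pivalic anhydride 22 (not isolated)
Conditions: t-BuCOCl, Et3N, THF, −20 °C; then LiCl, (R)-4-benzyloxazolidin-2-one, −20 °C to rt
Reagents that add atoms: pivaloyl chloride (in 22 only), CC(C)(C)C(=O)Cl; (R)-4-benzyloxazolidin-2-one, O=C1N[C@H](Cc2ccccc2)CO1
Why: The same one-flask mixed-anhydride N-acylation as in step 5, here with the (R)-auxiliary.

Step 15
Reactants: 23 (R)-4-benzyl-3-[2-(CoreAr–O)acetyl]oxazolidin-2-one; 24 4-(tert-butyldimethylsilyloxy)-3-methoxybenzaldehyde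
Product: 26 (R)-4-benzyl-3-{(2R,3S)-3-[4-(tert-butyldimethylsilyloxy)-3-methoxyphenyl]-3-hydroxy-2-(CoreAr–O)propanoyl}oxazolidin-2-one, via dibutylboron (Z)-enolate 25 (not isolated)
Conditions: Bu2BOTf, i-Pr2NEt, CH2Cl2, −78 to 0 °C; 24, −78 to 0 °C; pH 7 buffer, MeOH, H2O2, 0 °C
Reagents that add atoms: dibutylboron triflate (in 25 only), CCCCB(CCCC)OS(=O)(=O)C(F)(F)F
Why: Evans syn glycolate aldol reaction, established for aryloxyacetyl oxazolidinones; the (R)-auxiliary sets the ether carbon as 2R (the Cβ of the target, S after reduction), while the carbinol centre formed alongside (3S) belongs to the threo series and is replaced in steps 17 and 18.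

Step 16
Reactants: 26 the (2R,3S) glycolate aldol adduct
Product: 27 (1S,2S)-1-[4-(tert-butyldimethylsilyloxy)-3-methoxyphenyl]-2-(CoreAr–O)propane-1,3-diol
Conditions: LiBH4, THF–MeOH, 0 °C
Reagents that add atoms: none
Why: Reductive removal of the auxiliary as in step 8; it gives the threo diol and returns the auxiliary.

Step 17
Reactants: 27 the threo (1S,2S) diol
Product: 28 (S)-1-[4-(tert-butyldimethylsilyloxy)-3-methoxyphenyl]-3-hydroxy-2-(CoreAr–O)propan-1-one
Conditions: MnO2 (excess), CH2Cl2, rt
Reagents that add atoms: none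
Why: MnO2 oxidises benzylic alcohols on electron-rich rings much faster than saturated primary alcohols, and the neutral heterogeneous conditions should leave the adjacent Cβ stereocentre untouched.

Step 18
Reactants: 28 the (S) β-hydroxy aryl ketone
Product: 29 (1R,2S)-1-[4-(tert-butyldimethylsilyloxy)-3-methoxyphenyl]-2-(CoreAr–O)propane-1,3-diol
Conditions: RuCl[(S,S)-TsDPEN](p-cymene) (2 mol %), HCO2H–Et3N (5:2), CH2Cl2, 25 °C
Reagents that add atoms: none
Why: Noyori–Ikariya asymmetric transfer hydrogenation of an aryl ketone; the catalyst recognises the aryl group and the (S,S) ligand is expected to deliver hydride to give the 1R carbinol (the mirror-image catalyst is used if the sense proves opposite).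

Step 19
Reactants: 29 the silylated erythro (1R,2S) diol
Product: 30 the target, (1R,2S)-1-(4-hydroxy-3-methoxyphenyl)-2-{4-[(2R,3R)-3-(hydroxymethyl)-5-(3-hydroxypropyl)-7-methoxy-2,3-dihydrobenzofuran-2-yl]-2,6-dimethoxyphenoxy}propane-1,3-diol
Conditions: Bu4NF (6 equiv), THF, 0 °C to rt; aq. NH4Cl
Reagents that add atoms: none
Why: Fluoride removes the aryl TBS and both alkyl TIPS groups in one operation under basic conditions, under which neither the benzylic carbinol nor the cis ring should ionise.

## Compound list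

1 | dihydroconiferyl alcohol, 4-(3-hydroxypropyl)-2-methoxyphenol | COc1cc(CCCO)ccc1O | starting material
2 | allyl bromide | C=CCBr | starting material
3 | 3-[3-methoxy-4-(prop-2-enyloxy)phenyl]propan-1-ol | COc1cc(CCCO)ccc1OCC=C | intermediate
4 | 4-(3-hydroxypropyl)-2-methoxy-6-(prop-2-enyl)phenol | COc1cc(CCCO)cc(CC=C)c1O | intermediate
5 | triisopropyl{2-methoxy-6-(prop-2-enyl)-4-[3-(triisopropylsilyloxy)propyl]phenoxy}silane | COc1cc(CCCO[Si](C(C)C)(C(C)C)C(C)C)cc(CC=C)c1O[Si](C(C)C)(C(C)C)C(C)C | intermediate
6 | 2-{3-methoxy-2-(triisopropylsilyloxy)-5-[3-(triisopropylsilyloxy)propyl]phenyl}acetaldehyde | COc1cc(CCCO[Si](C(C)C)(C(C)C)C(C)C)cc(CC=O)c1O[Si](C(C)C)(C(C)C)C(C)C | intermediate (not isolated)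
7 | 2-{3-methoxy-2-(triisopropylsilyloxy)-5-[3-(triisopropylsilyloxy)propyl]phenyl}acetic acid | COc1cc(CCCO[Si](C(C)C)(C(C)C)C(C)C)cc(CC(=O)O)c1O[Si](C(C)C)(C(C)C)C(C)C | intermediate
8 | mixed anhydride of 7 with pivalic acid | COc1cc(CCCO[Si](C(C)C)(C(C)C)C(C)C)cc(CC(=O)OC(=O)C(C)(C)C)c1O[Si](C(C)C)(C(C)C)C(C)C | intermediate (not isolated)
9 | (S)-4-benzyl-3-(2-{3-methoxy-2-(triisopropylsilyloxy)-5-[3-(triisopropylsilyloxy)propyl]phenyl}acetyl)oxazolidin-2-one | COc1cc(CCCO[Si](C(C)C)(C(C)C)C(C)C)cc(CC(=O)N2[C@@H](Cc3ccccc3)COC2=O)c1O[Si](C(C)C)(C(C)C)C(C)C | intermediate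
10 | syringaldehyde | COc1cc(C=O)cc(OC)c1O | starting material
11 | 3,5-dimethoxy-4-(prop-2-enyloxy)benzaldehyde | COc1cc(C=O)cc(OC)c1OCC=C | intermediate
12 | dibutylboron (Z)-enolate of 9 | CCCCB(CCCC)O/C(=C\c1cc(CCCO[Si](C(C)C)(C(C)C)C(C)C)cc(OC)c1O[Si](C(C)C)(C(C)C)C(C)C)N1[C@@H](Cc2ccccc2)COC1=O | intermediate (not isolated)
13 | (S)-4-benzyl-3-[(2S,3S)-3-[3,5-dimethoxy-4-(prop-2-enyloxy)phenyl]-3-hydroxy-2-{3-methoxy-2-(triisopropylsilyloxy)-5-[3-(triisopropylsilyloxy)propyl]phenyl}propanoyl]oxazolidin-2-one | C=CCOc1c(OC)cc([C@@H](O)[C@H](c2cc(CCCO[Si](C(C)C)(C(C)C)C(C)C)cc(OC)c2O[Si](C(C)C)(C(C)C)C(C)C)C(=O)N2[C@@H](Cc3ccccc3)COC2=O)cc1OC | intermediate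
14 | (1S,2R)-1-[3,5-dimethoxy-4-(prop-2-enyloxy)phenyl]-2-{3-methoxy-2-(triisopropylsilyloxy)-5-[3-(triisopropylsilyloxy)propyl]phenyl}propane-1,3-diol | C=CCOc1c(OC)cc([C@@H](O)[C@H](c2cc(CCCO[Si](C(C)C)(C(C)C)C(C)C)cc(OC)c2O[Si](C(C)C)(C(C)C)C(C)C)CO)cc1OC | intermediate
15 | (2R,3S)-3-[3,5-dimethoxy-4-(prop-2-enyloxy)phenyl]-3-hydroxy-2-{3-methoxy-2-(triisopropylsilyloxy)-5-[3-(triisopropylsilyloxy)propyl]phenyl}propyl 4-methylbenzenesulfonate | C=CCOc1c(OC)cc([C@@H](O)[C@H](c2cc(CCCO[Si](C(C)C)(C(C)C)C(C)C)cc(OC)c2O[Si](C(C)C)(C(C)C)C(C)C)COS(=O)(=O)c2ccc(C)cc2)cc1OC | intermediate (not isolated)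
16 | cis-(2S,3R)-2-[3,5-dimethoxy-4-(prop-2-enyloxy)phenyl]-3-{3-methoxy-2-(triisopropylsilyloxy)-5-[3-(triisopropylsilyloxy)propyl]phenyl}oxetane | C=CCOc1c(OC)cc([C@H]2OC[C@H]2c2cc(CCCO[Si](C(C)C)(C(C)C)C(C)C)cc(OC)c2O[Si](C(C)C)(C(C)C)C(C)C)cc1OC | intermediate
17 | 2-{(2S,3R)-2-[3,5-dimethoxy-4-(prop-2-enyloxy)phenyl]oxetan-3-yl}-6-methoxy-4-[3-(triisopropylsilyloxy)propyl]phenol (key-step precursor) | C=CCOc1c(OC)cc([C@H]2OC[C@H]2c2cc(CCCO[Si](C(C)C)(C(C)C)C(C)C)cc(OC)c2O)cc1OC | intermediate
18 | {(2R,3R)-2-[3,5-dimethoxy-4-(prop-2-enyloxy)phenyl]-7-methoxy-5-[3-(triisopropylsilyloxy)propyl]-2,3-dihydrobenzofuran-3-yl}methanol (key-step product) | C=CCOc1c(OC)cc([C@@H]2Oc3c(OC)cc(CCCO[Si](C(C)C)(C(C)C)C(C)C)cc3[C@@H]2CO)cc1OC | intermediate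
19 | (2R,3R)-2-[3,5-dimethoxy-4-(prop-2-enyloxy)phenyl]-7-methoxy-3-(triisopropylsilyloxymethyl)-5-[3-(triisopropylsilyloxy)propyl]-2,3-dihydrobenzofuran | C=CCOc1c(OC)cc([C@@H]2Oc3c(OC)cc(CCCO[Si](C(C)C)(C(C)C)C(C)C)cc3[C@@H]2CO[Si](C(C)C)(C(C)C)C(C)C)cc1OC | intermediate
20 | 2-(CoreAr–O)acetaldehyde | O=CCOc1c(OC)cc([C@@H]2Oc3c(OC)cc(CCCO[Si](C(C)C)(C(C)C)C(C)C)cc3[C@@H]2CO[Si](C(C)C)(C(C)C)C(C)C)cc1OC | intermediate (not isolated)
21 | 2-(CoreAr–O)acetic acid | OC(=O)COc1c(OC)cc([C@@H]2Oc3c(OC)cc(CCCO[Si](C(C)C)(C(C)C)C(C)C)cc3[C@@H]2CO[Si](C(C)C)(C(C)C)C(C)C)cc1OC | intermediate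
22 | mixed anhydride of 21 with pivalic acid | CC(C)(C)C(=O)OC(=O)COc1c(OC)cc([C@@H]2Oc3c(OC)cc(CCCO[Si](C(C)C)(C(C)C)C(C)C)cc3[C@@H]2CO[Si](C(C)C)(C(C)C)C(C)C)cc1OC | intermediate (not isolated)
23 | (R)-4-benzyl-3-[2-(CoreAr–O)acetyl]oxazolidin-2-one | O=C(COc1c(OC)cc([C@@H]2Oc3c(OC)cc(CCCO[Si](C(C)C)(C(C)C)C(C)C)cc3[C@@H]2CO[Si](C(C)C)(C(C)C)C(C)C)cc1OC)N1[C@H](Cc2ccccc2)COC1=O | intermediate
24 | 4-(tert-butyldimethylsilyloxy)-3-methoxybenzaldehyde | COc1cc(C=O)ccc1O[Si](C)(C)C(C)(C)C | starting material
25 | dibutylboron (Z)-enolate of 23 | CCCCB(CCCC)O/C(=C\Oc1c(OC)cc([C@@H]2Oc3c(OC)cc(CCCO[Si](C(C)C)(C(C)C)C(C)C)cc3[C@@H]2CO[Si](C(C)C)(C(C)C)C(C)C)cc1OC)N1[C@H](Cc2ccccc2)COC1=O | intermediate (not isolated)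
26 | (R)-4-benzyl-3-{(2R,3S)-3-[4-(tert-butyldimethylsilyloxy)-3-methoxyphenyl]-3-hydroxy-2-(CoreAr–O)propanoyl}oxazolidin-2-one | COc1cc([C@H](O)[C@H](C(=O)N2[C@H](Cc3ccccc3)COC2=O)Oc2c(OC)cc([C@@H]3Oc4c(OC)cc(CCCO[Si](C(C)C)(C(C)C)C(C)C)cc4[C@@H]3CO[Si](C(C)C)(C(C)C)C(C)C)cc2OC)ccc1O[Si](C)(C)C(C)(C)C | intermediate
27 | (1S,2S)-1-[4-(tert-butyldimethylsilyloxy)-3-methoxyphenyl]-2-(CoreAr–O)propane-1,3-diol (threo) | COc1cc([C@H](O)[C@H](CO)Oc2c(OC)cc([C@@H]3Oc4c(OC)cc(CCCO[Si](C(C)C)(C(C)C)C(C)C)cc4[C@@H]3CO[Si](C(C)C)(C(C)C)C(C)C)cc2OC)ccc1O[Si](C)(C)C(C)(C)C | intermediate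
28 | (S)-1-[4-(tert-butyldimethylsilyloxy)-3-methoxyphenyl]-3-hydroxy-2-(CoreAr–O)propan-1-one | COc1cc(C(=O)[C@H](CO)Oc2c(OC)cc([C@@H]3Oc4c(OC)cc(CCCO[Si](C(C)C)(C(C)C)C(C)C)cc4[C@@H]3CO[Si](C(C)C)(C(C)C)C(C)C)cc2OC)ccc1O[Si](C)(C)C(C)(C)C | intermediate
29 | (1R,2S)-1-[4-(tert-butyldimethylsilyloxy)-3-methoxyphenyl]-2-(CoreAr–O)propane-1,3-diol (erythro) | COc1cc([C@@H](O)[C@H](CO)Oc2c(OC)cc([C@@H]3Oc4c(OC)cc(CCCO[Si](C(C)C)(C(C)C)C(C)C)cc4[C@@H]3CO[Si](C(C)C)(C(C)C)C(C)C)cc2OC)ccc1O[Si](C)(C)C(C)(C)C | intermediate
30 | (1R,2S)-1-(4-hydroxy-3-methoxyphenyl)-2-{4-[(2R,3R)-3-(hydroxymethyl)-5-(3-hydroxypropyl)-7-methoxy-2,3-dihydrobenzofuran-2-yl]-2,6-dimethoxyphenoxy}propane-1,3-diol | COc1cc([C@@H](O)[C@H](CO)Oc2c(OC)cc([C@@H]3Oc4c(OC)cc(CCCO)cc4[C@@H]3CO)cc2OC)ccc1O | target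

## Step count and least certain steps

Total: 19 steps. Longest linear sequence: 18 steps (steps 1–5 and 7–19); step 6 is a one-step side branch.

**Step 11 (key step).** Three processes may go wrong: attack of the phenoxide at the unsubstituted oxetane carbon, which is sterically easier and equally 5-exo-tet; ionisation of the benzylic C–O bond before the new bond forms, which would lose the inversion and drain towards the trans ring; or no ring opening at a temperature the substrate tolerates. The fallback sets out from 14 and forms the same O1–C2 bond with inversion by known chemistry. The primary hydroxyl is silylated (TIPSCl, imidazole) to the (1S,2R) tris-silyl ether F1. The aryl silyl ether is removed selectively (Bu4NF/AcOH, 0 °C) to the phenol F2. An intramolecular Mitsunobu etherification (PPh3, DIAD, THF, 0 °C) then closes the ring with inversion at the benzylic carbon and comes back to the route at 19.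

**Step 9.** The benzylic alkoxide may fragment (Grob-type cleavage of the central C–C bond, favoured because a conjugated alkene and an aryl aldehyde would result), or the 4-exo-tet closure may be slowed by the developing clash of the two cis aryl groups. The fallback sets out from 14 and avoids the alkoxide altogether. The primary hydroxyl is converted at −78 °C (Tf2O, 2,6-di-tert-butyl-4-methylpyridine) into the (2R,3S) primary triflate F3. On warming, the neutral benzylic hydroxyl displaces the triflate while the hindered base takes up the acid. This comes back to the route at 16.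

**Step 18.** The β-hydroxy ketone may lose the Cβ configuration by enolisation, or lose formaldehyde by retro-aldol cleavage in the amine/formic acid medium. The substrate bias may also oppose the catalyst and give poor facial selectivity. The fallback sets out from 27 and inverts Cα by substitution instead of oxidation and reduction. The primary hydroxyl is silylated (TBSCl, imidazole) to the (1S,2S) silyl ether F4. A Mitsunobu reaction with 4-nitrobenzoic acid (PPh3, DIAD) gives the inverted (1R,2S) 4-nitrobenzoate F5. Methanolysis (K2CO3, MeOH) removes the ester and the aryl silyl group to give the erythro phenol F6. Desilylation as in step 19 comes back to the route at 30.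

## Further compounds

F1 | step 11 | (1S,2R)-1-[3,5-dimethoxy-4-(prop-2-enyloxy)phenyl]-2-{3-methoxy-2-(triisopropylsilyloxy)-5-[3-(triisopropylsilyloxy)propyl]phenyl}-3-(triisopropylsilyloxy)propan-1-ol | C=CCOc1c(OC)cc([C@@H](O)[C@H](c2cc(CCCO[Si](C(C)C)(C(C)C)C(C)C)cc(OC)c2O[Si](C(C)C)(C(C)C)C(C)C)CO[Si](C(C)C)(C(C)C)C(C)C)cc1OC
F2 | step 11 | (1S,2R)-1-[3,5-dimethoxy-4-(prop-2-enyloxy)phenyl]-2-{2-hydroxy-3-methoxy-5-[3-(triisopropylsilyloxy)propyl]phenyl}-3-(triisopropylsilyloxy)propan-1-ol | C=CCOc1c(OC)cc([C@@H](O)[C@H](c2cc(CCCO[Si](C(C)C)(C(C)C)C(C)C)cc(OC)c2O)CO[Si](C(C)C)(C(C)C)C(C)C)cc1OC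
F3 | step 9 | (2R,3S)-3-[3,5-dimethoxy-4-(prop-2-enyloxy)phenyl]-3-hydroxy-2-{3-methoxy-2-(triisopropylsilyloxy)-5-[3-(triisopropylsilyloxy)propyl]phenyl}propyl trifluoromethanesulfonate | C=CCOc1c(OC)cc([C@@H](O)[C@H](c2cc(CCCO[Si](C(C)C)(C(C)C)C(C)C)cc(OC)c2O[Si](C(C)C)(C(C)C)C(C)C)COS(=O)(=O)C(F)(F)F)cc1OC
F4 | step 18 | (1S,2S)-3-(tert-butyldimethylsilyloxy)-1-[4-(tert-butyldimethylsilyloxy)-3-methoxyphenyl]-2-(CoreAr–O)propan-1-ol | COc1cc([C@H](O)[C@H](CO[Si](C)(C)C(C)(C)C)Oc2c(OC)cc([C@@H]3Oc4c(OC)cc(CCCO[Si](C(C)C)(C(C)C)C(C)C)cc4[C@@H]3CO[Si](C(C)C)(C(C)C)C(C)C)cc2OC)ccc1O[Si](C)(C)C(C)(C)C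
F5 | step 18 | (1R,2S)-3-(tert-butyldimethylsilyloxy)-1-[4-(tert-butyldimethylsilyloxy)-3-methoxyphenyl]-2-(CoreAr–O)propyl 4-nitrobenzoate | COc1cc([C@@H](OC(=O)c2ccc(cc2)[N+](=O)[O-])[C@H](CO[Si](C)(C)C(C)(C)C)Oc2c(OC)cc([C@@H]3Oc4c(OC)cc(CCCO[Si](C(C)C)(C(C)C)C(C)C)cc4[C@@H]3CO[Si](C(C)C)(C(C)C)C(C)C)cc2OC)ccc1O[Si](C)(C)C(C)(C)C
F6 | step 18 | 4-[(1R,2S)-3-(tert-butyldimethylsilyloxy)-1-hydroxy-2-(CoreAr–O)propyl]-2-methoxyphenol | COc1cc([C@@H](O)[C@H](CO[Si](C)(C)C(C)(C)C)Oc2c(OC)cc([C@@H]3Oc4c(OC)cc(CCCO[Si](C(C)C)(C(C)C)C(C)C)cc4[C@@H]3CO[Si](C(C)C)(C(C)C)C(C)C)cc2OC)ccc1O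
A1 | alternative 1 | (2R,3R)-2-(4-benzyloxy-3,5-dimethoxyphenyl)-7-methoxy-3-(triisopropylsilyloxymethyl)-2,3-dihydrobenzofuran-5-carbaldehyde | c1ccccc1COc1c(OC)cc([C@@H]2Oc3c(OC)cc(C=O)cc3[C@@H]2CO[Si](C(C)C)(C(C)C)C(C)C)cc1OC
A2 | alternative 1 | (1R,2R)-1-(4-benzyloxy-3,5-dimethoxyphenyl)-2-(2-fluoro-5-formyl-3-methoxyphenyl)-3-(triisopropylsilyloxy)propan-1-ol | c1ccccc1COc1c(OC)cc([C@H](O)[C@@H](CO[Si](C(C)C)(C(C)C)C(C)C)c2cc(C=O)cc(OC)c2F)cc1OC
A3 | alternative 2 | methyl (2R,3S)-2-(3,5-dimethoxy-4-triisopropylsilyloxyphenyl)-7-methoxy-5-(3-methoxy-3-oxopropyl)-2,3-dihydrobenzofuran-3-carboxylate | CC(C)[Si](C(C)C)(C(C)C)Oc1c(OC)cc([C@@H]2Oc3c(OC)cc(CCC(=O)OC)cc3[C@@H]2C(=O)OC)cc1OC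
A4 | alternative 2 | methyl 2-diazo-2-[2-(3,5-dimethoxy-4-triisopropylsilyloxybenzyloxy)-3-methoxy-5-(3-methoxy-3-oxopropyl)phenyl]acetate | CC(C)[Si](C(C)C)(C(C)C)Oc1c(OC)cc(COc2c(OC)cc(CCC(=O)OC)cc2C(=[N+]=[N-])C(=O)OC)cc1OC
A5 | alternative 3 | methyl (2R,3S)-2-(4-tert-butyldimethylsilyloxy-3,5-dimethoxyphenyl)-7-methoxy-5-(3-methoxy-3-oxopropyl)-2,3-dihydrobenzofuran-3-carboxylate | CC(C)(C)[Si](C)(C)Oc1c(OC)cc([C@@H]2Oc3c(OC)cc(CCC(=O)OC)cc3[C@@H]2C(=O)OC)cc1OC
A6 | alternative 3 | methyl 3-[(2S)-2-(4-tert-butyldimethylsilyloxy-3,5-dimethoxyphenyl)-3-diazo-8-methoxy-4-oxochroman-6-yl]propanoate | CC(C)(C)[Si](C)(C)Oc1c(OC)cc([C@@H]2Oc3c(OC)cc(CCC(=O)OC)cc3C(=O)C2=[N+]=[N-])cc1OC
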